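The synthesis rests on cutting both C–O bonds of the oxirane ring (O8, quaternary benzylic Cq, methylene C9). Cq also carries the C10 oxymethyl arm. Removing O8 and the isovaleryl group therefore leaves Cq=C9 next to a free C10 hydroxyl. This is a 2-arylallyl alcohol, a substrate for Sharpless asymmetric epoxidation. In one operation that step forms Cq–O8 and C9–O8, closes the three-membered ring and sets the only stereocentre. Its precursor is 2-(3-hydroxyprop-1-en-2-yl)-4-methoxy-5-methylphenyl tiglate, made by Suzuki coupling. The phenol already carries its final ester, so the oxirane never has an unprotected phenol as neighbour. Isovalerylation of C10–OH ends the route.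

Key step: step 7

Remark on the chemistry: Cq is S in the epoxy alcohol and R in the target with no change in space, because esterification raises C10 above C9 in the CIP ranking; a Payne shift of the epoxy alkoxide is degenerate here (inversion at Cq plus exchange of the roles of C9 and C10) and returns the same enantiomer, so base cannot racemise Cq.

Step 1
Reactants: 1 4-methoxy-3-methylphenol
Product: 2 2-bromo-4-methoxy-5-methylphenol
Conditions: NBS (1.0 equiv), MeCN, −10 → 0 °C, dark
Reagents that add atoms: N-bromosuccinimide, O=C1CCC(=O)N1Br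
Why: Electrophilic aromatic bromination, in which the free hydroxyl is the strongest director, its para position is blocked by OCH3 and the ortho site between OH and CH3 is crowded, so bromine should enter the open ortho carbon that is also para to the methyl group.

Step 2
Reactants: 3 2-bromoprop-2-en-1-ol
Product: 4 [(2-bromoprop-2-en-1-yl)oxy](tert-butyl)dimethylsilane
Conditions: TBSCl, imidazole, CH2Cl2, 0 °C → rt
Reagents that add atoms: tert-butyldimethylsilyl chloride, CC(C)(C)[Si](C)(C)Cl
Why: Imidazole-promoted silylation of a primary alcohol, to which the vinyl bromide is inert.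

Step 3
Reactants: 4 [(2-bromoprop-2-en-1-yl)oxy](tert-butyl)dimethylsilane
Product: 5 tert-butyldimethyl{[2-(4,4,5,5-tetramethyl-1,3,2-dioxaborolan-2-yl)prop-2-en-1-yl]oxy}silane
Conditions: B2pin2, PdCl2(PPh3)2 (3 mol %), PPh3 (6 mol %), KOPh, toluene, 50 °C
Reagents that add atoms: bis(pinacolato)diboron, CC1(C)OB(OC1(C)C)B1OC(C)(C)C(C)(C)O1
Why: Miyaura borylation of a 1-alkenyl bromide (oxidative addition to zerovalent palladium, bromide–phenoxide exchange, transmetalation with B2pin2, reductive elimination), chosen over bromine–lithium exchange because a 2-lithioallyl silyl ether can suffer O-to-C silyl migration.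

Step 4
Reactants: 2 2-bromo-4-methoxy-5-methylphenol; 5 tert-butyldimethyl{[2-(4,4,5,5-tetramethyl-1,3,2-dioxaborolan-2-yl)prop-2-en-1-yl]oxy}silane
Product: 6 2-{3-[(tert-butyldimethylsilyl)oxy]prop-1-en-2-yl}-4-methoxy-5-methylphenol
Conditions: Pd(OAc)2 (3 mol %), SPhos (2-dicyclohexylphosphino-2',6'-dimethoxybiphenyl, 6 mol %), K3PO4, dioxane/H2O, 80 °C
Reagents that add atoms: none
Why: Suzuki–Miyaura coupling, in which the electron-rich biaryl phosphine speeds oxidative addition into the electron-rich ortho-oxygenated aryl bromide, unprotected 2-bromophenols are accepted under aqueous phosphate, and the primary TBS ether withstands the base.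

Step 5
Reactants: 6 2-{3-[(tert-butyldimethylsilyl)oxy]prop-1-en-2-yl}-4-methoxy-5-methylphenol; 7 tiglic acid, (E)-2-methylbut-2-enoic acid
Product: 8 2-{3-[(tert-butyldimethylsilyl)oxy]prop-1-en-2-yl}-4-methoxy-5-methylphenyl (E)-2-methylbut-2-enoate
Conditions: DCC, DMAP (10 mol %), CH2Cl2, 0 °C → rt
Reagents that add atoms: tiglic acid (7), C/C=C(\C)C(=O)O
Why: Steglich esterification, in which DMAP relays the tigloyl group from the O-acylisourea to the phenol without a stoichiometric amine base, so neither loss of the E geometry nor deconjugation through a vinylketene (a hazard of the acid chloride with Et3N) is expected.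

Step 6
Reactants: 8 2-{3-[(tert-butyldimethylsilyl)oxy]prop-1-en-2-yl}-4-methoxy-5-methylphenyl (E)-2-methylbut-2-enoate
Product: 9 2-(3-hydroxyprop-1-en-2-yl)-4-methoxy-5-methylphenyl (E)-2-methylbut-2-enoate
Conditions: HF·pyridine, pyridine, THF, 0 °C → rt
Reagents that add atoms: none
Why: Fluoride-driven Si–O cleavage in a weakly acidic buffer, which releases the C10 hydroxyl as the neutral alcohol and not as an alkoxide (as Bu4NF would), so the neighbouring aryl ester should not be attacked.

Step 7
Reactants: 9 2-(3-hydroxyprop-1-en-2-yl)-4-methoxy-5-methylphenyl (E)-2-methylbut-2-enoate; 10 tert-butyl hydroperoxide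
Product: 11 2-[(2S)-2-(hydroxymethyl)oxiran-2-yl]-4-methoxy-5-methylphenyl (E)-2-methylbut-2-enoate
Conditions: Ti(OtBu)4 (10 mol %), L-(+)-DIPT (12 mol %), t-BuOOH (2 equiv, anhydrous in decane), powdered 4 Å MS, CH2Cl2, −25 °C
Reagents that add atoms: tert-butyl hydroperoxide (10), CC(C)(C)OO
Why: This is the Sharpless asymmetric epoxidation in its catalytic molecular-sieve variant, a reaction with ample precedent for 2-alkyl- and 2-arylallyl alcohols. Ligand exchange places the C10 alkoxide of 9 and an η2-bound tert-butylperoxide on the same metal centre of the binuclear titanium tartrate (tetravalent titanium), and the Cq=C9 π bond attacks the peroxide oxygen that does not carry the tert-butyl group along the O–O axis while tert-butoxide stays on the metal. Both C–O bonds arise in this single concerted, spiro-oriented event, so the oxirane (O8, Cq, C9) closes by [2+1] oxygen-atom transfer and not by a displacement. The only stereocontrol element is the (R,R)-tartrate: with L-(+)-DIPT the tethered alkene can offer only the Si face of Cq (ranking C10 > aryl > C9), the same sense that converts methallyl alcohol into (S)-2-methylglycidol, hence S at Cq. Two selectivities are needed, enantioface and choice of alkene, and both depend on the C10–O–Ti tether, which the conjugated, electron-poor tiglate C=C lacks. Ti(OtBu)4 in place of the isopropoxide, low loading and −25 °C leave only tertiary alcohols in solution, which should keep alkoxide attack on the aryl ester and on the benzylic oxirane slow.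

Step 8
Reactants: 11 2-[(2S)-2-(hydroxymethyl)oxiran-2-yl]-4-methoxy-5-methylphenyl (E)-2-methylbut-2-enoate; 12 isovaleryl chloride (3-methylbutanoyl chloride)
Product: 13 2-{(2R)-2-[(3-methylbutanoyloxy)methyl]oxiran-2-yl}-4-methoxy-5-methylphenyl (E)-2-methylbut-2-enoate (target)
Conditions: Et3N (2 equiv), CH2Cl2, −20 °C
Reagents that add atoms: isovaleryl chloride (12), CC(C)CC(=O)Cl
Why: Acyl chloride esterification of a primary alcohol, the acylation type used to derivatise sensitive glycidols, which is fast at −20 °C, binds HCl as an ammonium salt too weakly acidic to open the oxirane, and touches no bond at Cq.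

Compound list
1 | 4-methoxy-3-methylphenol | Cc1cc(O)ccc1OC | starting material
2 | 2-bromo-4-methoxy-5-methylphenol | Cc1cc(O)c(Br)cc1OC | intermediate
3 | 2-bromoprop-2-en-1-ol | C=C(Br)CO | starting material
4 | [(2-bromoprop-2-en-1-yl)oxy](tert-butyl)dimethylsilane | C=C(Br)CO[Si](C)(C)C(C)(C)C | intermediate
5 | tert-butyldimethyl{[2-(4,4,5,5-tetramethyl-1,3,2-dioxaborolan-2-yl)prop-2-en-1-yl]oxy}silane | C=C(CO[Si](C)(C)C(C)(C)C)B1OC(C)(C)C(C)(C)O1 | intermediate
6 | 2-{3-[(tert-butyldimethylsilyl)oxy]prop-1-en-2-yl}-4-methoxy-5-methylphenol | Cc1cc(O)c(cc1OC)C(=C)CO[Si](C)(C)C(C)(C)C | intermediate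
7 | tiglic acid, (E)-2-methylbut-2-enoic acid | C/C=C(\C)C(=O)O | starting material
8 | 2-{3-[(tert-butyldimethylsilyl)oxy]prop-1-en-2-yl}-4-methoxy-5-methylphenyl (E)-2-methylbut-2-enoate | C/C=C(\C)C(=O)Oc1cc(C)c(OC)cc1C(=C)CO[Si](C)(C)C(C)(C)C | intermediate
9 | 2-(3-hydroxyprop-1-en-2-yl)-4-methoxy-5-methylphenyl (E)-2-methylbut-2-enoate | C/C=C(\C)C(=O)Oc1cc(C)c(OC)cc1C(=C)CO | intermediate
10 | tert-butyl hydroperoxide | CC(C)(C)OO | starting material
11 | 2-[(2S)-2-(hydroxymethyl)oxiran-2-yl]-4-methoxy-5-methylphenyl (E)-2-methylbut-2-enoate | C/C=C(\C)C(=O)Oc1cc(C)c(OC)cc1[C@]1(CO)CO1 | intermediate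
12 | isovaleryl chloride (3-methylbutanoyl chloride) | CC(C)CC(=O)Cl | starting material
13 | 2-{(2R)-2-[(3-methylbutanoyloxy)methyl]oxiran-2-yl}-4-methoxy-5-methylphenyl (E)-2-methylbut-2-enoate, CNP0108422.1 | C/C=C(\C)C(=O)Oc1cc(C)c(OC)cc1[C@]1(COC(=O)CC(C)C)CO1 | target

Total step count: 8.
Longest linear sequence: 7 steps (3 → 4 → 5 → 6 → 8 → 9 → 11 → 13).

Steps most likely to fail

**Step 7.**
- What may go wrong:
  - Facial discrimination may be incomplete, because the twisted ortho-acyloxyaryl group crowds the catalyst around a 1,1-disubstituted alkene.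
  - Titanium may mediate a shift of the tigloyl group from the phenol oxygen to the bound C10 alkoxide.
  - The benzylic oxirane may be opened by Lewis acid with participation of the neighbouring ester.
- Precaution: the usual aqueous NaOH hydrolysis of the tartrate is left out. The tartrate is removed by chromatography on amine-deactivated silica.
- Fallback (resolution instead of asymmetric catalysis, no titanium), setting out from 9:
  - Buffered peracid epoxidation (mCPBA, NaHCO3, CH2Cl2, 0 °C) selects the more electron-rich styrene-type alkene. It should give racemic 2-[2-(hydroxymethyl)oxiran-2-yl]-4-methoxy-5-methylphenyl (E)-2-methylbut-2-enoate F1.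
  - Lipase-catalysed kinetic resolution with vinyl acetate in diisopropyl ether is a known way to resolve 2-substituted oxiranemethanols. The enzyme is chosen by screening for faster acetylation of the (R)-alcohol, with Burkholderia cepacia and Pseudomonas fluorescens lipases as first candidates.
  - The unwanted antipode would become 2-{(2S)-2-[(acetyloxy)methyl]oxiran-2-yl}-4-methoxy-5-methylphenyl (E)-2-methylbut-2-enoate F2, and the (S)-alcohol would be left untouched.
  - After chromatographic separation the route is rejoined at 11.

**Step 6.**
- What may go wrong: the tigloyl group may migrate to the newly freed primary hydroxyl, or the aryl ester may be cleaved, during or after silyl removal.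
- Fallback (no hydroxyl protecting group, base-free C–C coupling as the last operation before the epoxidation), setting out from 2:
  - Steglich esterification with 7 (DCC, DMAP, CH2Cl2) gives 2-bromo-4-methoxy-5-methylphenyl (E)-2-methylbut-2-enoate F3.
  - α-Selective hydrostannation of commercial propargyl alcohol (Bu3SnH, Mo(CO)3(CNtBu)3 cat., THF, 55 °C) supplies 2-(tributylstannyl)prop-2-en-1-ol F4.
  - Stille coupling of the two (Pd(PPh3)4, CuI, DMF, 70 °C) needs neither base nor fluoride. It comes back to the route at 9.

**Step 4.**
- What may go wrong: oxidative addition into the electron-rich bromophenoxide may be slow, so that protodeboronation of the 1-substituted vinylboronate consumes the coupling partner.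
- Fallback (reversal of polarity), setting out from 2:
  - Double lithiation (n-BuLi, 2.2 equiv, Et2O, −78 → 0 °C), trapping with B(OiPr)3 and work-up with dilute HCl give (2-hydroxy-5-methoxy-4-methylphenyl)boronic acid F5.
  - F5 is coupled with vinyl bromide 4 (Pd(PPh3)4, Na2CO3, DME/H2O, 80 °C). The vinyl bromide adds readily to zerovalent palladium.
  - The sequence returns at 6 and makes step 3 unnecessary.

Further compounds
F1 | step 7 | racemic 2-[2-(hydroxymethyl)oxiran-2-yl]-4-methoxy-5-methylphenyl (E)-2-methylbut-2-enoate | C/C=C(\C)C(=O)Oc1cc(C)c(OC)cc1C1(CO)CO1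
F2 | step 7 | 2-{(2S)-2-[(acetyloxy)methyl]oxiran-2-yl}-4-methoxy-5-methylphenyl (E)-2-methylbut-2-enoate | C/C=C(\C)C(=O)Oc1cc(C)c(OC)cc1[C@@]1(COC(C)=O)CO1
F3 | step 6 | 2-bromo-4-methoxy-5-methylphenyl (E)-2-methylbut-2-enoate | C/C=C(\C)C(=O)Oc1cc(C)c(OC)cc1Br
F4 | step 6 | 2-(tributylstannyl)prop-2-en-1-ol | C=C(CO)[Sn](CCCC)(CCCC)CCCC
F5 | step 4 | (2-hydroxy-5-methoxy-4-methylphenyl)boronic acid | Cc1cc(O)c(cc1OC)B(O)O
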